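**Target:** (2R,3R)-taxifolin joined through C8 to C3 of a (2S,3R)-eriodictyol unit (2,3-trans in both units), C30H22O13.

## Retrosynthetic overview

1. Target 11 ⇐ octa-O-benzyl biflavanone 10 by hydrogenolysis (last step).
2. 10 ⇐ chalcone 9: the O1–C2 bond of the upper flavanone is closed by a catalyst-controlled 6-endo oxa-Michael addition (sets C2; C3 settles trans). This pyranone ring is the only ring built.
3. 9 ⇐ 8 ⇐ deoxybenzoin 6 + aldehyde 7: Knoevenagel condensation, then unmasking of the single phenol.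
4. 6 ⇐ ketone 2 + bromide 5: the bond between the two flavonoid units by Pd-catalysed ketone α-arylation at C8 of the taxifolin unit.
5. 5 ⇐ (+)-taxifolin 3 (supplies all rings and both stereocentres of the lower unit); 2 ⇐ 1.

Assumption: (+)-taxifolin (dihydroquercetin), 1-[2-hydroxy-4,6-bis(benzyloxy)phenyl]ethan-1-one and 3,4-bis(benzyloxy)benzaldehyde are bought as catalogue compounds.

## Route

**Step 1**
Reactants: 1 1-[2-hydroxy-4,6-bis(benzyloxy)phenyl]ethan-1-one
Product: 2 1-[2,4-bis(benzyloxy)-6-(methoxymethoxy)phenyl]ethan-1-one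
Conditions: NaH, MOMCl, DMF, 0 °C to 25 °C
Reagents that add atoms: chloromethyl methyl ether, COCCl
Why: Williamson-type O-alkylation of the sodium phenoxide masks the phenol that later becomes the ring oxygen as an acid-labile MOM ether; no stereocentre is involved.

**Step 2**
Reactants: 3 (+)-taxifolin, (2R,3R)-2-(3,4-dihydroxyphenyl)-3,5,7-trihydroxychroman-4-one
Product: 4 (2R,3R)-5,7-bis(benzyloxy)-2-[3,4-bis(benzyloxy)phenyl]-3-hydroxychroman-4-one
Conditions: BnBr, K2CO3, DMF, 25 to 45 °C, argon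
Reagents that add atoms: benzyl bromide, BrCc1ccccc1
Why: Williamson etherification of the four phenols (carbonate does not ionise the 3-OH) gives the known tetra-O-benzyl ether with the purchased 2R,3R centres untouched, and the 5-O-benzyl group is what directs the next substitution to C8.

**Step 3**
Reactants: 4 tetra-O-benzyltaxifolin
Product: 5 (2R,3R)-5,7-bis(benzyloxy)-2-[3,4-bis(benzyloxy)phenyl]-8-bromo-3-hydroxychroman-4-one
Conditions: NBS, CH2Cl2, −20 to 0 °C, dark
Reagents that add atoms: N-bromosuccinimide, O=C1CCC(=O)N1Br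
Why: electrophilic aromatic bromination of the trioxygenated ring A, expected at the less hindered C8 (between O1 and O7) by analogy with 5,7-di-O-alkyl flavonoids and tetra-O-benzylcatechin; no stereocentre is touched.

**Step 4**
Reactants: 2 MOM-protected ketone; 5 C8 bromide
Product: 6 (2R,3R)-5,7-bis(benzyloxy)-2-[3,4-bis(benzyloxy)phenyl]-8-{2-[2,4-bis(benzyloxy)-6-(methoxymethoxy)phenyl]-2-oxoethyl}-3-hydroxychroman-4-one
Conditions: Pd2(dba)3, XPhos, K3PO4, toluene, 85 °C (2 in 1.5-fold excess)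
Reagents that add atoms: none
Why: Buchwald–Hartwig-type palladium-catalysed α-arylation of a methyl ketone with a hindered, electron-rich aryl bromide; the weak phosphate base spares the epimerisable taxifolin centres, and the two ortho oxygens stop a second arylation.

**Step 5**
Reactants: 6 deoxybenzoin; 7 3,4-bis(benzyloxy)benzaldehyde
Product: 8 (2R,3R)-5,7-bis(benzyloxy)-2-[3,4-bis(benzyloxy)phenyl]-8-{(E)-3-[2,4-bis(benzyloxy)-6-(methoxymethoxy)phenyl]-1-[3,4-bis(benzyloxy)phenyl]-3-oxoprop-1-en-2-yl}-3-hydroxychroman-4-one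
Conditions: piperidine, AcOH (cat.), toluene, 4 Å molecular sieves, 80 °C
Reagents that add atoms: none
Why: Knoevenagel-type amine-catalysed aldol condensation at the doubly activated CH2 gives the α-aryl chalcone as the E isomer (aroyl trans to the new aryl); the adduct is no more crowded than C3 of the target itself.

**Step 6**
Reactants: 8 MOM-protected α-aryl chalcone
Product: 9 (2R,3R)-5,7-bis(benzyloxy)-2-[3,4-bis(benzyloxy)phenyl]-8-{(E)-3-[2,4-bis(benzyloxy)-6-hydroxyphenyl]-1-[3,4-bis(benzyloxy)phenyl]-3-oxoprop-1-en-2-yl}-3-hydroxychroman-4-one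
Conditions: HCl (0.5 M), MeOH/THF, 25 °C
Reagents that add atoms: none
Why: acid-catalysed methanolysis of the aryl MOM acetal frees only the 2'-phenol, leaving benzyl ethers and the enone intact; 2'-hydroxy-6'-alkoxychalcones do not cyclise under such mild acid.

**Step 7**
Reactants: 9 2'-hydroxy-α-aryl chalcone
Product: 10 (2R,3R)-5,7-bis(benzyloxy)-8-{(2S,3R)-5,7-bis(benzyloxy)-2-[3,4-bis(benzyloxy)phenyl]-4-oxochroman-3-yl}-2-[3,4-bis(benzyloxy)phenyl]-3-hydroxychroman-4-one
Conditions: 3-{[3,5-bis(trifluoromethyl)phenyl]amino}-4-{[(9R)-6'-methoxycinchonan-9-yl]amino}cyclobut-3-ene-1,2-dione (C32H28F6N4O3, the squaramide of 9-amino-9-deoxy-epi-quinidine, 10 mol %), toluene, 0 °C then 25 °C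
Reagents that add atoms: none
Why: Proposed new method: catalyst-controlled 6-endo-trig oxa-Michael cyclisation of a non-activated α-aryl-2'-hydroxychalcone, in which the quinuclidine nitrogen takes the phenol proton while the squaramide N–H pair binds the enone carbonyl, so the ion-paired phenoxide is delivered to one face of the β-carbon and the new C–O bond sets C2 as S, after which the enol is protonated and C3 (α to the ketone and benzylic) equilibrates under the same amine to the diequatorial trans 3R isomer, closure being effectively irreversible because the 6'-benzyloxy and twisted α-aryl groups destabilise the chalcone; the closest known reaction types are the cinchona-thiourea-catalysed enantioselective oxa-Michael cyclisation of α-alkoxycarbonyl-2'-hydroxychalcones to flavanones and the racemic base-mediated cyclisation of α-aryl-2'-hydroxychalcones to trans-2,3-diarylchroman-4-ones.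

**Step 8**
Reactants: 10 octa-O-benzyl biflavanone
Product: 11 (2R,3R)-8-[(2S,3R)-2-(3,4-dihydroxyphenyl)-5,7-dihydroxy-4-oxochroman-3-yl]-2-(3,4-dihydroxyphenyl)-3,5,7-trihydroxychroman-4-one
Conditions: H2 (1 atm), Pd(OH)2/C, THF/MeOH, 25 °C
Reagents that add atoms: none
Why: catalytic hydrogenolysis of the eight benzyl ethers under neutral conditions releases the target without enolisation or ring opening, so all four stereocentres are kept.

## Compound list

1 | 1-[2-hydroxy-4,6-bis(benzyloxy)phenyl]ethan-1-one | CC(=O)c1c(O)cc(OCc2ccccc2)cc1OCc1ccccc1 | starting material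
2 | 1-[2,4-bis(benzyloxy)-6-(methoxymethoxy)phenyl]ethan-1-one | CC(=O)c1c(OCOC)cc(OCc2ccccc2)cc1OCc1ccccc1 | intermediate
3 | (+)-taxifolin, (2R,3R)-2-(3,4-dihydroxyphenyl)-3,5,7-trihydroxychroman-4-one | Oc1cc(O)c2c(c1)O[C@H](c1ccc(O)c(O)c1)[C@@H](O)C2=O | starting material
4 | (2R,3R)-5,7-bis(benzyloxy)-2-[3,4-bis(benzyloxy)phenyl]-3-hydroxychroman-4-one | O=C1c2c(OCc3ccccc3)cc(OCc3ccccc3)cc2O[C@H](c2ccc(OCc3ccccc3)c(OCc3ccccc3)c2)[C@H]1O | intermediate
5 | (2R,3R)-5,7-bis(benzyloxy)-2-[3,4-bis(benzyloxy)phenyl]-8-bromo-3-hydroxychroman-4-one | O=C1c2c(OCc3ccccc3)cc(OCc3ccccc3)c(Br)c2O[C@H](c2ccc(OCc3ccccc3)c(OCc3ccccc3)c2)[C@H]1O | intermediate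
6 | (2R,3R)-5,7-bis(benzyloxy)-2-[3,4-bis(benzyloxy)phenyl]-8-{2-[2,4-bis(benzyloxy)-6-(methoxymethoxy)phenyl]-2-oxoethyl}-3-hydroxychroman-4-one | O=C1c2c(OCc3ccccc3)cc(OCc3ccccc3)c(CC(=O)c3c(OCOC)cc(OCc4ccccc4)cc3OCc3ccccc3)c2O[C@H](c2ccc(OCc3ccccc3)c(OCc3ccccc3)c2)[C@H]1O | intermediate
7 | 3,4-bis(benzyloxy)benzaldehyde | O=Cc1ccc(OCc2ccccc2)c(OCc2ccccc2)c1 | starting material
8 | (2R,3R)-5,7-bis(benzyloxy)-2-[3,4-bis(benzyloxy)phenyl]-8-{(E)-3-[2,4-bis(benzyloxy)-6-(methoxymethoxy)phenyl]-1-[3,4-bis(benzyloxy)phenyl]-3-oxoprop-1-en-2-yl}-3-hydroxychroman-4-one | O=C1c2c(OCc3ccccc3)cc(OCc3ccccc3)c(/C(=C\c3ccc(OCc4ccccc4)c(OCc4ccccc4)c3)C(=O)c3c(OCOC)cc(OCc4ccccc4)cc3OCc3ccccc3)c2O[C@H](c2ccc(OCc3ccccc3)c(OCc3ccccc3)c2)[C@H]1O | intermediate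
9 | (2R,3R)-5,7-bis(benzyloxy)-2-[3,4-bis(benzyloxy)phenyl]-8-{(E)-3-[2,4-bis(benzyloxy)-6-hydroxyphenyl]-1-[3,4-bis(benzyloxy)phenyl]-3-oxoprop-1-en-2-yl}-3-hydroxychroman-4-one | O=C1c2c(OCc3ccccc3)cc(OCc3ccccc3)c(/C(=C\c3ccc(OCc4ccccc4)c(OCc4ccccc4)c3)C(=O)c3c(O)cc(OCc4ccccc4)cc3OCc3ccccc3)c2O[C@H](c2ccc(OCc3ccccc3)c(OCc3ccccc3)c2)[C@H]1O | intermediate
10 | (2R,3R)-5,7-bis(benzyloxy)-8-{(2S,3R)-5,7-bis(benzyloxy)-2-[3,4-bis(benzyloxy)phenyl]-4-oxochroman-3-yl}-2-[3,4-bis(benzyloxy)phenyl]-3-hydroxychroman-4-one | O=C1c2c(OCc3ccccc3)cc(OCc3ccccc3)cc2O[C@H](c2ccc(OCc3ccccc3)c(OCc3ccccc3)c2)[C@H]1c1c(OCc3ccccc3)cc(OCc3ccccc3)c2c1O[C@H](c1ccc(OCc3ccccc3)c(OCc3ccccc3)c1)[C@@H](O)C2=O | intermediate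
11 | (2R,3R)-8-[(2S,3R)-2-(3,4-dihydroxyphenyl)-5,7-dihydroxy-4-oxochroman-3-yl]-2-(3,4-dihydroxyphenyl)-3,5,7-trihydroxychroman-4-one | O=C1c2c(O)cc(O)cc2O[C@H](c2ccc(O)c(O)c2)[C@H]1c1c(O)cc(O)c2c1O[C@H](c1ccc(O)c(O)c1)[C@@H](O)C2=O | target

## Step count and risks

Total step count: 8. Longest linear sequence: 7 steps (3 → 4 → 5 → 6 → 8 → 9 → 10 → 11).

**Step 7 (proposed new cyclisation).** Risks are slow turnover on a non-activated enone, a mismatch with the remote taxifolin stereocentres, and an unproven facial sense. The quinidine-derived catalyst is assigned to the 2S-forming face by analogy only; the sense must be calibrated on the simple α-phenyl chalcone, with the quinine-derived pseudo-enantiomer as the first adjustment. The fallback uses known chemistry, sets out from 9 and comes back at 10. Chalcone 9 is cyclised under the classical conditions for chalcone–flavanone isomerisation (NaOAc, EtOH, reflux), which give the two trans isomers without facial control: 10 and its upper-unit (2R,3S)-flavanone diastereomer F6. The taxifolin unit makes these diastereomers, so they are separated on silica. F6 is re-equilibrated through ring opening and closure (piperidine, EtOH, 60 °C) and recycled.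

**Step 4 (α-arylation).** Risks are the di-ortho-substituted, electron-rich bromide and the base-sensitive α-ketol of the taxifolin unit (epimerisation, or oxidation through a palladium alkoxide). The fallback sets out from 2 and 5 and comes back at 6. Ketone 2 is first converted (TMSOTf, Et3N, CH2Cl2, 0 °C) into its trimethylsilyl enol ether F1. This preformed enol silane is then coupled with 5 under base-free fluoride activation (Pd(dba)2, P(tBu)3, ZnF2, CsF, DMF, 80 °C), so no free enolate or alkoxide is ever present.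

**Step 5 (Knoevenagel condensation).** Risks are the crowded methylene and prolonged amine and heat on the taxifolin unit. The fallback avoids the condensation on 6 altogether; it sets out from 5 (with 2 and 7) and comes back at 8. Claisen–Schmidt condensation of 2 with 7 (KOH, EtOH/THF, 25 °C) gives the MOM-protected chalcone F2. Addition of bromine (pyridinium tribromide, CH2Cl2, −20 °C, to favour the alkene over ring A) gives the erythro dibromide F3, which loses HBr with Et3N to give the (Z)-α-bromochalcone F4. Bromide 5 is converted by Miyaura borylation (B2pin2, KOAc, Pd(OAc)2, SPhos, 1,4-dioxane, 90 °C) into the C8 pinacol boronate F5. F5 is coupled in the same flask with F4 (aqueous K3PO4, 70 °C, Suzuki–Miyaura, retention of alkene geometry) to give 8.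

## Further compounds

F1 | step 4 | {1-[2,4-bis(benzyloxy)-6-(methoxymethoxy)phenyl]ethenyl}oxy(trimethyl)silane | C=C(O[Si](C)(C)C)c1c(OCOC)cc(OCc2ccccc2)cc1OCc1ccccc1
F2 | step 5 | (E)-1-[2,4-bis(benzyloxy)-6-(methoxymethoxy)phenyl]-3-[3,4-bis(benzyloxy)phenyl]prop-2-en-1-one | O=C(/C=C/c1ccc(OCc2ccccc2)c(OCc2ccccc2)c1)c1c(OCOC)cc(OCc2ccccc2)cc1OCc1ccccc1
F3 | step 5 | rac-(2R,3S)-2,3-dibromo-1-[2,4-bis(benzyloxy)-6-(methoxymethoxy)phenyl]-3-[3,4-bis(benzyloxy)phenyl]propan-1-one (racemic, one enantiomer drawn) | O=C([C@@H](Br)[C@@H](Br)c1ccc(OCc2ccccc2)c(OCc2ccccc2)c1)c1c(OCOC)cc(OCc2ccccc2)cc1OCc1ccccc1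
F4 | step 5 | (Z)-2-bromo-1-[2,4-bis(benzyloxy)-6-(methoxymethoxy)phenyl]-3-[3,4-bis(benzyloxy)phenyl]prop-2-en-1-one | O=C(/C(Br)=C/c1ccc(OCc2ccccc2)c(OCc2ccccc2)c1)c1c(OCOC)cc(OCc2ccccc2)cc1OCc1ccccc1
F5 | step 5 | (2R,3R)-5,7-bis(benzyloxy)-2-[3,4-bis(benzyloxy)phenyl]-3-hydroxy-8-(4,4,5,5-tetramethyl-1,3,2-dioxaborolan-2-yl)chroman-4-one | O=C1c2c(OCc3ccccc3)cc(OCc3ccccc3)c(B3OC(C)(C)C(C)(C)O3)c2O[C@H](c2ccc(OCc3ccccc3)c(OCc3ccccc3)c2)[C@H]1O
F6 | step 7 | (2R,3R)-5,7-bis(benzyloxy)-8-{(2R,3S)-5,7-bis(benzyloxy)-2-[3,4-bis(benzyloxy)phenyl]-4-oxochroman-3-yl}-2-[3,4-bis(benzyloxy)phenyl]-3-hydroxychroman-4-one | O=C1c2c(OCc3ccccc3)cc(OCc3ccccc3)cc2O[C@@H](c2ccc(OCc3ccccc3)c(OCc3ccccc3)c2)[C@@H]1c1c(OCc3ccccc3)cc(OCc3ccccc3)c2c1O[C@H](c1ccc(OCc3ccccc3)c(OCc3ccccc3)c1)[C@@H](O)C2=O
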